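Plan
1. Cuts: first the two interflavan bonds, C4 of fisetinidol unit U6 to C6 and C4 of fisetinidol unit U8 to C8 of the catechin ring A. Then, in each of the three pyran rings C, the C3–C4 bond (as a C3=C4 olefin, ring-closing metathesis) and the O1–C2 bond (allylic etherification).
2. Enabling feature: in ring C of the catechin unit, C4 is a bare benzylic CH2 next to a C3 carbinol that is trans to the C2 aryl group. This is the retron of an anti-Markovnikov hydration of a C3=C4 olefin. O1 ties the vinyl groups on C4a and C2 into a 1,7-diene held by the flat C4a–C8a–O1 unit, so ring C can close at C3–C4.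
3. Forward: one cinnamyl carbonate and two o-vinylphenols give two aryl allyl ethers, and each is closed to a flav-3-ene. The C3=C4 bond is the branching point: hydroboration gives the nucleophile (benzylated catechin), and epoxidation in methanol gives the electrophile (4-methoxyfisetinidol).
4. Union on catechin ring A: a glutarate tether between the two 3-O atoms takes the first electrophile to C8 from the β face. A 3-O-acetyl electrophile then takes the only free carbon, C6, from the α face. Bromine caps on C6 of both resorcinol rings stop self-condensation.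
5. Stereochemistry: the three C2 centres come from one iridium/phosphoramidite catalyst. The three C3 centres are relayed from C2 (reagent anti to the aryl group). C4 of U8 comes from the tether (3,4-cis) and C4 of U6 from acetoxonium participation (3,4-trans).
6. Tether, acetate, bromine caps and benzyl groups leave in the last two steps.

Key step: step 7

Assumption: the (Sa,S,S) enantiomer of the ligand L, O,O'-(1,1'-binaphthyl-2,2'-diyl) N,N-bis(1-phenylethyl)phosphoramidite, is taken to give the (S)-configured branched ethers drawn below; if the sense of induction is the opposite, its mirror image is used and nothing else changes.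

Step 1
Reactants: 1 3,4-bis(benzyloxy)benzaldehyde
Product: 2 ethyl (E)-3-[3,4-bis(benzyloxy)phenyl]acrylate
Conditions: (EtO)2P(O)CH2CO2Et, NaH, THF, 0 °C to rt
Reagents that add atoms: triethyl phosphonoacetate, CCOC(=O)CP(=O)(OCC)OCC
Why: Horner–Wadsworth–Emmons olefination of an aromatic aldehyde with a stabilised phosphonate anion should give the (E)-cinnamate.

Step 2
Reactants: 2 ethyl (E)-3-[3,4-bis(benzyloxy)phenyl]acrylate
Product: 3 (E)-3-[3,4-bis(benzyloxy)phenyl]prop-2-en-1-ol
Conditions: i-Bu2AlH (2.2 equiv), CH2Cl2, −78 °C; aq. potassium sodium tartrate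
Reagents that add atoms: none
Why: 1,2-reduction of an α,β-unsaturated ester with i-Bu2AlH should give the allylic alcohol and leave the olefin geometry and the benzyl ethers untouched.

Step 3
Reactants: 3 (E)-3-[3,4-bis(benzyloxy)phenyl]prop-2-en-1-ol
Product: 4 (E)-3-[3,4-bis(benzyloxy)phenyl]allyl methyl carbonate
Conditions: ClCO2Me, pyridine, CH2Cl2, 0 °C
Reagents that add atoms: methyl chloroformate, COC(=O)Cl
Why: Acylation of a primary allylic alcohol with a chloroformate installs the leaving group that also supplies the base (methoxide) in the allylic substitution.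

Step 4
Reactants: 5 2,4,6-trihydroxybenzaldehyde
Product: 6 4,6-bis(benzyloxy)-2-hydroxybenzaldehyde
Conditions: BnBr (2.05 equiv), K2CO3, DMF, rt
Reagents that add atoms: benzyl bromide, BrCc1ccccc1
Why: In this Williamson etherification the para hydroxyl and one ortho hydroxyl react, while the last hydroxyl is locked in a hydrogen bond to the formyl oxygen and stays free.

Step 5
Reactants: 6 4,6-bis(benzyloxy)-2-hydroxybenzaldehyde
Product: 7 3,5-bis(benzyloxy)-2-vinylphenol
Conditions: MePPh3Br (2.5 equiv), KOtBu (2.4 equiv), THF, 0 °C to rt; used at once, no acid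
Reagents that add atoms: methyltriphenylphosphonium bromide, C[P+](c1ccccc1)(c1ccccc1)c1ccccc1.[Br-]
Why: Wittig methylenation with excess non-stabilised ylide tolerates the free phenol (as phenoxide), as known for salicylaldehydes.

Step 6
Reactants: 7 3,5-bis(benzyloxy)-2-vinylphenol; 4 (E)-3-[3,4-bis(benzyloxy)phenyl]allyl methyl carbonate
Product: 8 (S)-1,5-bis(benzyloxy)-3-{1-[3,4-bis(benzyloxy)phenyl]allyloxy}-2-vinylbenzene
Conditions: [Ir(cod)Cl]2 (2 mol %), (Sa,S,S)-L (4 mol %, pre-activated with n-PrNH2), K3PO4, THF, 40 °C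
Reagents that add atoms: none
Why: In this iridium-catalysed asymmetric allylic etherification, known for o-vinylphenols and cinnamyl carbonates, the phenoxide attacks the aryl-bearing terminus of the cyclometalated allyliridium–phosphoramidite complex anti to the metal, which should give the branched ether and set the future C2 under catalyst control.

Step 7
Reactants: 8 (S)-1,5-bis(benzyloxy)-3-{1-[3,4-bis(benzyloxy)phenyl]allyloxy}-2-vinylbenzene
Product: 9 (S)-5,7-bis(benzyloxy)-2-[3,4-bis(benzyloxy)phenyl]-2H-chromene (tetra-O-benzyl flav-3-ene)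
Conditions: second-generation Grubbs catalyst (4 mol %), 1,4-benzoquinone (10 mol %), CH2Cl2 (0.01 M), 40 °C, in the dark
Reagents that add atoms: none
Why: Ring-closing olefin metathesis by the metallacyclobutane mechanism: the ruthenium alkylidene loads on the less encumbered allylic vinyl group, the new carbene adds [2+2] to the styrene on C4a, and cycloreversion releases the C3=C4 bond, driven by loss of ethylene. The closest known reaction type is the ring-closing metathesis of o-vinylaryl allyl ethers to 2H-chromenes, also used directly after an iridium-catalysed allylic etherification. Ring C closes as a six-membered ring from a 1,7-diene whose termini are held near each other by the flat C4a–C8a–O1 unit, so cyclisation should outrun dimerisation at this dilution. No stereocentre is formed, and C2 should be kept because the neutral medium neither ionises the doubly activated C2–O1 bond nor touches C2–H; this centre then steers the reagent of step 8 to the face anti to the aryl group. The step needs metathesis to win over ruthenium hydride isomerisation of the allyl ether, which is secured by the substrate having only two terminal, monosubstituted olefins and by the added benzoquinone. Darkness and mild temperature avoid the electrocyclic ring opening that would racemise the 2H-chromene.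

Step 8
Reactants: 9 (S)-5,7-bis(benzyloxy)-2-[3,4-bis(benzyloxy)phenyl]-2H-chromene
Product: 11 5,7,3',4'-tetra-O-benzyl-(+)-catechin [(2R,3S)], via C3-alkylborane 10 (not isolated)
Conditions: BH3·THF, THF, 0 °C to rt; then NaOH, H2O2, 0 °C
Reagents that add atoms: borane–THF, B.C1CCOC1 (boron only in 10); hydrogen peroxide, OO
Why: In this hydroboration–oxidation of a flav-3-ene, boron goes to C3 (away from the electron-rich benzylic C4) on the face anti to the C2 aryl group and the C–B bond is oxidised with retention, so C2 is relayed into the 2,3-trans carbinol.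

Step 9
Reactants: 12 5-bromo-2,4-dihydroxybenzaldehyde
Product: 13 4-(benzyloxy)-5-bromo-2-hydroxybenzaldehyde
Conditions: BnBr (1.05 equiv), NaHCO3, KI (cat.), MeCN, 80 °C
Reagents that add atoms: benzyl bromide, BrCc1ccccc1
Why: Selective Williamson etherification of the more acidic 4-OH succeeds because the 2-OH is hydrogen-bonded to the formyl group, and the bromine already sits on the carbon that becomes C6 of the fisetinidol ring A.

Step 10
Reactants: 13 4-(benzyloxy)-5-bromo-2-hydroxybenzaldehyde
Product: 14 5-(benzyloxy)-4-bromo-2-vinylphenol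
Conditions: MePPh3Br (2.5 equiv), KOtBu (2.4 equiv), THF, 0 °C to rt
Reagents that add atoms: methyltriphenylphosphonium bromide, C[P+](c1ccccc1)(c1ccccc1)c1ccccc1.[Br-]
Why: Wittig methylenation as in step 5, in which the aryl bromide is inert to ylide and alkoxide.

Step 11
Reactants: 14 5-(benzyloxy)-4-bromo-2-vinylphenol; 4 (E)-3-[3,4-bis(benzyloxy)phenyl]allyl methyl carbonate
Product: 15 (S)-1-(benzyloxy)-5-{1-[3,4-bis(benzyloxy)phenyl]allyloxy}-2-bromo-4-vinylbenzene
Conditions: [Ir(cod)Cl]2 (2 mol %), (Sa,S,S)-L (4 mol %, pre-activated with n-PrNH2), K3PO4, THF, 40 °C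
Reagents that add atoms: none
Why: The same iridium-catalysed asymmetric allylic etherification as in step 6, with the same ligand enantiomer, should set C2 of both fisetinidol units in the same absolute sense.

Step 12
Reactants: 15 (S)-1-(benzyloxy)-5-{1-[3,4-bis(benzyloxy)phenyl]allyloxy}-2-bromo-4-vinylbenzene
Product: 16 (S)-7-(benzyloxy)-2-[3,4-bis(benzyloxy)phenyl]-6-bromo-2H-chromene
Conditions: second-generation Grubbs catalyst (4 mol %), 1,4-benzoquinone (10 mol %), CH2Cl2 (0.01 M), 40 °C, in the dark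
Reagents that add atoms: none
Why: Ring-closing metathesis of an o-vinylaryl allyl ether as in step 7, here with a less hindered styrene, should close the pyran ring without touching C2.

Step 13
Reactants: 16 (S)-7-(benzyloxy)-2-[3,4-bis(benzyloxy)phenyl]-6-bromo-2H-chromene
Product: 18 (2R,3S,4R)-7-(benzyloxy)-2-[3,4-bis(benzyloxy)phenyl]-6-bromo-4-methoxychroman-3-ol, via 3β,4β-epoxide 17 (not isolated)
Conditions: mCPBA, CH2Cl2/MeOH (1:1), 0 °C
Reagents that add atoms: 3-chloroperbenzoic acid, O=C(OO)c1cccc(Cl)c1; methanol, CO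
Why: Prilezhaev epoxidation on the face anti to the C2 aryl group sets C3, and the epoxide, whose C4–O bond is para to the 7-benzyloxy group and ortho to O1, opens at C4 by solvolysis in methanol, mainly anti, to the 3,4-trans methoxy alcohol (the C4 epimer serves equally because C4 is ionised later).

Step 14
Reactants: 11 5,7,3',4'-tetra-O-benzyl-(+)-catechin
Product: 19 5,7,3',4'-tetra-O-benzylcatechin 3-O-(hydrogen glutarate)
Conditions: glutaric anhydride, DMAP, Et3N, CH2Cl2, rt
Reagents that add atoms: glutaric anhydride, O=C1CCCC(=O)O1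
Why: DMAP-catalysed opening of a cyclic anhydride by the secondary 3-OH installs the five-carbon tether with a free acid end in one operation.

Step 15
Reactants: 19 5,7,3',4'-tetra-O-benzylcatechin 3-O-(hydrogen glutarate); 18 (2R,3S,4R)-7-(benzyloxy)-2-[3,4-bis(benzyloxy)phenyl]-6-bromo-4-methoxychroman-3-ol
Product: 20 glutarate diester that joins 3-O of tetra-O-benzylcatechin to 3-O of the 6-bromo-4-methoxy-tri-O-benzylfisetinidol
Conditions: DCC, DMAP, CH2Cl2, 0 °C to rt
Reagents that add atoms: none
Why: Steglich esterification joins acid and secondary alcohol under neutral to basic conditions that leave the acid-labile C4 methyl ether untouched.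

Step 16
Reactants: 20 glutarate diester of the two flavan units
Product: 21 6-bromo-7,3',4'-tri-O-benzylfisetinidol-(4β→8)-5,7,3',4'-tetra-O-benzylcatechin 3,3-O-glutarate (fourteen-membered macrocyclic diester, upper unit 2R,3S,4R)
Conditions: TMSOTf (0.3 equiv), 4 Å molecular sieves, CH2Cl2 (1 mM), −40 to 0 °C
Reagents that add atoms: none
Why: In this tethered intramolecular Friedel–Crafts flavanylation, known for diester-linked catechin pairs to give the 3,4-cis (4β→8) dimer, TMSOTf ionises the C4–OMe bond to the p-alkoxybenzylic cation and the short tether on the β-oriented 3-O should bring C8, the most nucleophilic carbon of catechin ring A, to the β face.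

Step 17
Reactants: 18 (2R,3S,4R)-7-(benzyloxy)-2-[3,4-bis(benzyloxy)phenyl]-6-bromo-4-methoxychroman-3-ol
Product: 22 (2R,3S,4R)-7-(benzyloxy)-2-[3,4-bis(benzyloxy)phenyl]-6-bromo-4-methoxychroman-3-yl acetate
Conditions: Ac2O, pyridine, DMAP (cat.), rt
Reagents that add atoms: acetic anhydride, CC(=O)OC(C)=O
Why: Routine acetylation provides the participating group that will direct the second coupling.

Step 18
Reactants: 21 macrocyclic (4β→8) dimer; 22 3-O-acetyl-4-methoxy electrophile
Product: 23 protected trimer: 6-bromo-tri-O-benzylfisetinidol-(4β→8)-[3-O-acetyl-6-bromo-tri-O-benzylfisetinidol-(4α→6)]-tetra-O-benzylcatechin, glutarate tether in place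
Conditions: TMSOTf (0.5 equiv), CH2Cl2, −20 to 0 °C, slow addition of 22 (1.5 equiv)
Reagents that add atoms: none
Why: In this intermolecular Friedel–Crafts flavanylation of a C8-blocked catechin unit, C6 is the only free carbon of the sole phloroglucinol-type ring, the bromine caps silence C6 of both resorcinol-type rings, the tether holds the first interflavan bond, and the 3-acetoxy group should bridge the β face of the C4 cation as an acetoxonium ion so that C6 adds from the α face (3,4-trans).

Step 19
Reactants: 23 protected trimer with tether and acetate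
Product: 24 deca-O-benzyl-6,6-dibromo trimer triol (three free 3-OH groups)
Conditions: NaOMe (cat.), MeOH/THF, 40 °C
Reagents that add atoms: none
Why: Base-catalysed transesterification removes the glutarate tether and the acetate in one operation and touches no stereocentre, benzyl ether or aryl bromide.

Step 20
Reactants: 24 deca-O-benzyl-6,6-dibromo trimer triol
Product: 25 fisetinidol-(4β→8)-catechin-(6→4α)-fisetinidol (target; U8 2R,3S,4R; U6 2R,3S,4S; catechin 2R,3S)
Conditions: H2 (1 atm), Pd(OH)2/C, Et3N (3 equiv), THF/MeOH, rt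
Reagents that add atoms: none
Why: Hydrogenolysis over Pd(OH)2/C should cleave the ten benzyl ethers and, with Et3N to take up HBr, both aryl bromides, while the cyclic O1–C2 ethers and the interflavan bonds of flavan-3-ols survive such conditions.

Compound list
1 | 3,4-bis(benzyloxy)benzaldehyde | O=Cc1ccc(OCc2ccccc2)c(OCc2ccccc2)c1 | starting material
2 | ethyl (E)-3-[3,4-bis(benzyloxy)phenyl]acrylate | CCOC(=O)/C=C/c1ccc(OCc2ccccc2)c(OCc2ccccc2)c1 | intermediate
3 | (E)-3-[3,4-bis(benzyloxy)phenyl]prop-2-en-1-ol | OC/C=C/c1ccc(OCc2ccccc2)c(OCc2ccccc2)c1 | intermediate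
4 | (E)-3-[3,4-bis(benzyloxy)phenyl]allyl methyl carbonate | COC(=O)OC/C=C/c1ccc(OCc2ccccc2)c(OCc2ccccc2)c1 | intermediate
5 | 2,4,6-trihydroxybenzaldehyde | O=Cc1c(O)cc(O)cc1O | starting material
6 | 4,6-bis(benzyloxy)-2-hydroxybenzaldehyde | O=Cc1c(O)cc(OCc2ccccc2)cc1OCc1ccccc1 | intermediate
7 | 3,5-bis(benzyloxy)-2-vinylphenol | C=Cc1c(O)cc(OCc2ccccc2)cc1OCc1ccccc1 | intermediate
8 | (S)-1,5-bis(benzyloxy)-3-{1-[3,4-bis(benzyloxy)phenyl]allyloxy}-2-vinylbenzene | C=Cc1c(OCc2ccccc2)cc(OCc2ccccc2)cc1O[C@H](c1ccc(OCc2ccccc2)c(OCc2ccccc2)c1)C=C | intermediate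
9 | (S)-5,7-bis(benzyloxy)-2-[3,4-bis(benzyloxy)phenyl]-2H-chromene | c1ccccc1COc1cc(OCc2ccccc2)c2c(c1)O[C@H](c1ccc(OCc3ccccc3)c(OCc3ccccc3)c1)C=C2 | intermediate
10 | C3-alkylborane of 9 (BH2 on C3, trans to the 2-aryl group) | c1ccccc1COc1cc(OCc2ccccc2)c2c(c1)O[C@H](c1ccc(OCc3ccccc3)c(OCc3ccccc3)c1)[C@@H](B)C2 | intermediate
11 | 5,7,3',4'-tetra-O-benzyl-(+)-catechin, (2R,3S) | c1ccccc1COc1cc(OCc2ccccc2)c2c(c1)O[C@H](c1ccc(OCc3ccccc3)c(OCc3ccccc3)c1)[C@@H](O)C2 | intermediate
12 | 5-bromo-2,4-dihydroxybenzaldehyde | O=Cc1cc(Br)c(O)cc1O | starting material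
13 | 4-(benzyloxy)-5-bromo-2-hydroxybenzaldehyde | O=Cc1cc(Br)c(OCc2ccccc2)cc1O | intermediate
14 | 5-(benzyloxy)-4-bromo-2-vinylphenol | C=Cc1cc(Br)c(OCc2ccccc2)cc1O | intermediate
15 | (S)-1-(benzyloxy)-5-{1-[3,4-bis(benzyloxy)phenyl]allyloxy}-2-bromo-4-vinylbenzene | C=Cc1cc(Br)c(OCc2ccccc2)cc1O[C@H](c1ccc(OCc2ccccc2)c(OCc2ccccc2)c1)C=C | intermediate
16 | (S)-7-(benzyloxy)-2-[3,4-bis(benzyloxy)phenyl]-6-bromo-2H-chromene | Brc1cc2c(cc1OCc1ccccc1)O[C@H](c1ccc(OCc3ccccc3)c(OCc3ccccc3)c1)C=C2 | intermediate
17 | 3β,4β-epoxide of 16 (oxirane oxygen trans to the 2-aryl group) | Brc1cc2c(cc1OCc1ccccc1)O[C@H](c1ccc(OCc3ccccc3)c(OCc3ccccc3)c1)[C@H]3O[C@H]32 | intermediate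
18 | (2R,3S,4R)-7-(benzyloxy)-2-[3,4-bis(benzyloxy)phenyl]-6-bromo-4-methoxychroman-3-ol | Brc1cc2c(cc1OCc1ccccc1)O[C@H](c1ccc(OCc3ccccc3)c(OCc3ccccc3)c1)[C@@H](O)[C@@H]2OC | intermediate
19 | 5,7,3',4'-tetra-O-benzylcatechin 3-O-(hydrogen glutarate) | c1ccccc1COc1cc(OCc2ccccc2)c2c(c1)O[C@H](c1ccc(OCc3ccccc3)c(OCc3ccccc3)c1)[C@@H](OC(=O)CCCC(=O)O)C2 | intermediate
20 | glutarate diester of 11 (3-O) and 18 (3-O) | c1ccccc1COc1cc(OCc2ccccc2)c2c(c1)O[C@H](c1ccc(OCc3ccccc3)c(OCc3ccccc3)c1)[C@@H](OC(=O)CCCC(=O)O[C@H]1[C@H](OC)c3cc(Br)c(OCc4ccccc4)cc3O[C@@H]1c1ccc(OCc3ccccc3)c(OCc3ccccc3)c1)C2 | intermediate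
21 | 6-bromo-tri-O-benzylfisetinidol-(4β→8)-tetra-O-benzylcatechin 3,3-O-glutarate (macrocycle) | c1ccccc1COc1c(Br)cc2c(c1)O[C@H](c1ccc(OCc3ccccc3)c(OCc3ccccc3)c1)[C@@H](OC(=O)CCCC(=O)O5)[C@H]2c1c(OCc2ccccc2)cc(OCc2ccccc2)c2c1O[C@H](c1ccc(OCc3ccccc3)c(OCc3ccccc3)c1)[C@@H]5C2 | intermediate
22 | (2R,3S,4R)-7-(benzyloxy)-2-[3,4-bis(benzyloxy)phenyl]-6-bromo-4-methoxychroman-3-yl acetate | CC(=O)O[C@H]1[C@H](OC)c2cc(Br)c(OCc3ccccc3)cc2O[C@@H]1c1ccc(OCc2ccccc2)c(OCc2ccccc2)c1 | intermediate
23 | protected trimer with glutarate tether, acetate, two bromine caps and ten benzyl ethers | c1ccccc1COc1c(Br)cc2c(c1)O[C@H](c1ccc(OCc3ccccc3)c(OCc3ccccc3)c1)[C@@H](OC(=O)CCCC(=O)O5)[C@H]2c1c(OCc2ccccc2)c([C@@H]2c3cc(Br)c(OCc4ccccc4)cc3O[C@H](c3ccc(OCc4ccccc4)c(OCc4ccccc4)c3)[C@H]2OC(C)=O)c(OCc2ccccc2)c2c1O[C@H](c1ccc(OCc3ccccc3)c(OCc3ccccc3)c1)[C@@H]5C2 | intermediate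
24 | deca-O-benzyl-6,6-dibromo trimer triol | c1ccccc1COc1c(Br)cc2c(c1)O[C@H](c1ccc(OCc3ccccc3)c(OCc3ccccc3)c1)[C@@H](O)[C@H]2c1c(OCc2ccccc2)c([C@@H]2c3cc(Br)c(OCc4ccccc4)cc3O[C@H](c3ccc(OCc4ccccc4)c(OCc4ccccc4)c3)[C@H]2O)c(OCc2ccccc2)c2c1O[C@H](c1ccc(OCc3ccccc3)c(OCc3ccccc3)c1)[C@@H](O)C2 | intermediate
25 | fisetinidol-(4β→8)-catechin-(6→4α)-fisetinidol (CNP0289228.2) | Oc1ccc2c(c1)O[C@H](c1ccc(O)c(O)c1)[C@@H](O)[C@H]2c1c(O)c([C@@H]2c3ccc(O)cc3O[C@H](c3ccc(O)c(O)c3)[C@H]2O)c(O)c2c1O[C@H](c1ccc(O)c(O)c1)[C@@H](O)C2 | target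

Total step count: 20
Longest linear sequence: 12 steps (1, 2, 3, 6, 7, 8, 14, 15, 16, 18, 19, 20)

Steps most likely to fail

1. Step 16 (tethered C4–C8 bond). The fourteen-membered transition state may be loose enough to allow α-face attack. The 3-acyloxy group may also take part and steer the arene to the α face, or intermolecular attack may outrun ring closure. The fallback sets out from 11 and 18 and comes back at 24. It gives up the tether and replaces stereocontrol by separation.
   - An excess of 11 is condensed with 18, whose free 3-OH cannot bridge the cation, using TiCl4 in CH2Cl2 at 0 °C.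
   - In the 5-deoxy series both C4 epimers of the C8-linked dimer are expected. The 3,4-cis epimer, the dimer diol 6-bromo-tri-O-benzylfisetinidol-(4β→8)-tetra-O-benzylcatechin F1, is isolated by chromatography.
   - Acetylation (Ac2O, pyridine) gives the dimer diacetate F2.
   - TMSOTf-promoted coupling of F2 with 22 at C6 gives the trimer triacetate F3, and NaOMe in MeOH/THF leads to 24.

2. Step 18 (bond to the crowded C6). Attack at a carbon flanked by two benzyloxy groups and a macrocycle may be slow. The cation could then be lost by elimination or by attack on less activated rings, or the first interflavan bond could be cleaved by acid. The fallback sets out from 21 and 18 and comes back at 25. It is a biomimetic condensation of the free phenols.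
   - 21 is methanolysed (NaOMe, MeOH/THF) to the dimer diol F1 and hydrogenolysed (H2, Pd(OH)2/C, Et3N) to fisetinidol-(4β→8)-catechin F4.
   - 18 is hydrogenolysed under the same basic conditions, which should spare the C4 ether, to 4-O-methylleucofisetinidin F5.
   - F4 and F5 are condensed in 0.1 M aqueous HCl at rt. The free 5-OH and 7-OH make C6 more nucleophilic and less crowded, and the cation is expected to be taken mainly from the α face.
   - 25 is purified on Sephadex LH-20.

3. Step 6 (the same chemistry recurs in step 11). The very electron-rich phenoxide may attack through carbon instead of oxygen. The branched ether, whose C–O bond is activated by both the dialkoxyphenyl and the vinyl group, may also re-ionise, with loss of enantiopurity and drift to the linear ether. The fallback sets out from 3 and 6 and comes back at 9. It is an organocatalytic domino oxa-Michael/aldol condensation.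
   - 3 is oxidised with MnO2 in CH2Cl2 to (E)-3-[3,4-bis(benzyloxy)phenyl]acrylaldehyde F6.
   - F6 and 6 are combined under iminium/enamine catalysis (α,α-diphenylprolinol trimethylsilyl ether of the appropriate handedness, 2-nitrobenzoic acid, toluene, molecular sieves).
   - The phenol adds to the iminium ion and sets C2. The enamine carbon C3 then closes ring C on the formyl carbon C4, and loss of water gives the 2H-chromene-3-carbaldehyde F7.
   - Decarbonylation with RhCl(PPh3)3 in toluene at no more than 80 °C gives 9.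
   - The same detour from 13 and F6, by way of the bromo-2H-chromene-3-carbaldehyde F8, reaches 16.

Further compounds
F1 | step 16 | 6-bromo-tri-O-benzylfisetinidol-(4β→8)-tetra-O-benzylcatechin (dimer diol) | c1ccccc1COc1c(Br)cc2c(c1)O[C@H](c1ccc(OCc3ccccc3)c(OCc3ccccc3)c1)[C@@H](O)[C@H]2c1c(OCc2ccccc2)cc(OCc2ccccc2)c2c1O[C@H](c1ccc(OCc3ccccc3)c(OCc3ccccc3)c1)[C@@H](O)C2
F2 | step 16 | dimer diacetate of F1 | c1ccccc1COc1c(Br)cc2c(c1)O[C@H](c1ccc(OCc3ccccc3)c(OCc3ccccc3)c1)[C@@H](OC(C)=O)[C@H]2c1c(OCc2ccccc2)cc(OCc2ccccc2)c2c1O[C@H](c1ccc(OCc3ccccc3)c(OCc3ccccc3)c1)[C@@H](OC(C)=O)C2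
F3 | step 16 | trimer triacetate (ten benzyl ethers, two bromine caps) | c1ccccc1COc1c(Br)cc2c(c1)O[C@H](c1ccc(OCc3ccccc3)c(OCc3ccccc3)c1)[C@@H](OC(C)=O)[C@H]2c1c(OCc2ccccc2)c([C@@H]2c3cc(Br)c(OCc4ccccc4)cc3O[C@H](c3ccc(OCc4ccccc4)c(OCc4ccccc4)c3)[C@H]2OC(C)=O)c(OCc2ccccc2)c2c1O[C@H](c1ccc(OCc3ccccc3)c(OCc3ccccc3)c1)[C@@H](OC(C)=O)C2
F4 | step 18 | fisetinidol-(4β→8)-catechin | Oc1ccc2c(c1)O[C@H](c1ccc(O)c(O)c1)[C@@H](O)[C@H]2c1c(O)cc(O)c2c1O[C@H](c1ccc(O)c(O)c1)[C@@H](O)C2
F5 | step 18 | 4-O-methylleucofisetinidin, (2R,3S,4R)-2-(3,4-dihydroxyphenyl)-4-methoxychroman-3,7-diol | O[C@H]1[C@H](OC)c2ccc(O)cc2O[C@@H]1c1ccc(O)c(O)c1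
F6 | step 6 | (E)-3-[3,4-bis(benzyloxy)phenyl]acrylaldehyde | O=C/C=C/c1ccc(OCc2ccccc2)c(OCc2ccccc2)c1
F7 | step 6 | 5,7-bis(benzyloxy)-2-[3,4-bis(benzyloxy)phenyl]-2H-chromene-3-carbaldehyde (C2 as in 9) | c1ccccc1COc1cc(OCc2ccccc2)c2c(c1)O[C@H](c1ccc(OCc3ccccc3)c(OCc3ccccc3)c1)C(C=O)=C2
F8 | step 6 | 7-(benzyloxy)-2-[3,4-bis(benzyloxy)phenyl]-6-bromo-2H-chromene-3-carbaldehyde (C2 as in 16) | Brc1cc2c(cc1OCc1ccccc1)O[C@H](c1ccc(OCc3ccccc3)c(OCc3ccccc3)c1)C(C=O)=C2
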